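**Plan**

Ring atoms are numbered C1 (ketone), C2 (=CH), C3 (bearing CH2O), C4 (carbinol), C5 (oxirane CH) and C6 (oxirane carbon bearing the farnesyl chain). The retrosynthesis first cuts the ester C–O bond to the hydroxymethylglutarate, then, in one operation, the ring bonds C2–C3 and C5–C6 together with the oxirane C6–O bond.
Enabling feature: C2 and C6 are the two α-carbons of the single ketone C1, and an oxirane fused at C5–C6 next to that ketone is the mark of a Darzens closure. C3 and C5 stand 1,3 across C4, at the β-carbon and carbonyl level of an α-oxygenated enal. A phenylsulfinyl group at C2 is added as a removable activator that later becomes the C2=C3 double bond.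
Forward: a farnesyl-bearing γ-chloro-β-keto sulfoxide (steps 1 to 3) and (Z)-2,4-bis(silyloxy)but-2-enal (steps 4 and 5) are joined in step 6. That step closes the carbocycle (Michael addition, then aldol), then the oxirane, then forms the enone. The half ester from (R)-mevalonolactone (steps 8 and 9) is attached to the freed primary hydroxyl, and the silicon groups are removed last.
Stereochemistry: a chiral primary amine sets C3 of the Michael adduct. This centre relays to C4, C5 and C6 through the chair-like Darzens closure and is then erased by the sulfoxide elimination. The side-chain carbinol centre comes from (R)-mevalonolactone.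

Key step: step 6

Abbreviations: farnesyl = (2E,6E)-3,7,11-trimethyldodeca-2,6,10-trien-1-yl; TBS = tert-butyldimethylsilyl; SEM = 2-(trimethylsilyl)ethoxymethyl.

Assumption: one pseudoenantiomer of the cinchona-derived primary amine is taken to deliver the donor to the face of the enal β-carbon that gives the (3R) adduct; which one is not assigned in advance, and nothing else changes with the choice.

**Route**

Step 1
Reactants: 1 methyl 2-chloro-3-oxobutanoate; 2 (2E,6E)-farnesyl bromide
Product: 3 methyl (4E,8E)-2-acetyl-2-chloro-5,9,13-trimethyltetradeca-4,8,12-trienoate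
Conditions: K2CO3, acetone, rt
Reagents that add atoms: none
Why: C-alkylation of the doubly stabilised potassium enolate with the allylic bromide (acetoacetic ester alkylation, SN2) should give the quaternary carbon without touching the triene; the new centre is racemic and is not carried into the target.

Step 2
Reactants: 3 methyl (4E,8E)-2-acetyl-2-chloro-5,9,13-trimethyltetradeca-4,8,12-trienoate
Product: 4 methyl (4E,8E)-2-chloro-5,9,13-trimethyltetradeca-4,8,12-trienoate
Conditions: NaOMe (0.2 equiv), MeOH, 0 °C
Reagents that add atoms: none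
Why: methoxide adds to the ketone of the non-enolisable β-keto ester and retro-Claisen cleavage (deacetylation) expels the α-chloro ester enolate, which methanol protonates; the centre stays racemic and is reset in step 6.

Step 3
Reactants: 4 methyl (4E,8E)-2-chloro-5,9,13-trimethyltetradeca-4,8,12-trienoate; 5 methyl phenyl sulfoxide
Product: 7 (5E,9E)-3-chloro-6,10,14-trimethyl-1-(phenylsulfinyl)pentadeca-5,9,13-trien-2-one, via lithiomethyl phenyl sulfoxide 6 (not isolated)
Conditions: LiN(iPr)2 (2.2 equiv), 5 (2.2 equiv), THF, −78 °C; then 4, −78 to −40 °C; aq. NH4Cl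
Reagents that add atoms: none
Why: Claisen-type acylation of the α-sulfinyl carbanion by the ester is a known route to γ-chloro-β-keto sulfoxides, and the second equivalent of carbanion deprotonates the product and shields it from over-addition; the centres at sulfur and at the chlorine-bearing carbon are left as mixtures because both are erased or reset in step 6.

Step 4
Reactants: 8 (tert-butyldimethylsilyloxy)acetaldehyde (two molecules)
Product: 9 2,4-bis(TBS-oxy)-3-hydroxybutanal
Conditions: L-proline (10 mol%), DMF, rt
Reagents that add atoms: none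
Why: the proline enamine aldol dimerisation of α-silyloxy acetaldehydes should stop at the dimer; its two new stereocentres are immaterial because both are destroyed in step 5.

Step 5
Reactants: 9 2,4-bis(TBS-oxy)-3-hydroxybutanal
Product: 11 (2Z)-2,4-bis(TBS-oxy)but-2-enal, via aldol mesylate 10 (not isolated)
Conditions: MsCl, Et3N, CH2Cl2, 0 °C to rt
Reagents that add atoms: none
Why: mesylation of the β-hydroxyl and E1cB loss of mesylate through the aldehyde enolate (aldol dehydration) should give the conjugated enal with the CH2OTBS group trans to the formyl group, that is the Z isomer.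

Step 6
Reactants: 7 (5E,9E)-3-chloro-6,10,14-trimethyl-1-(phenylsulfinyl)pentadeca-5,9,13-trien-2-one; 11 (2Z)-2,4-bis(TBS-oxy)but-2-enal
Product: 14 (1R,5R,6R)-5-(TBS-oxy)-4-[(TBS-oxy)methyl]-1-farnesyl-7-oxabicyclo[4.1.0]hept-3-en-2-one, via Michael adduct aldehyde 12 (not isolated), via epoxy keto sulfoxide 13 (not isolated)
Conditions: 9-amino-9-deoxy-epi-quinidine or 9-amino-9-deoxy-epi-quinine (20 mol%, the pseudoenantiomer that delivers the (3R) adduct 12), 2-fluorobenzoic acid (40 mol%), PhMe, rt; then K2CO3, rt; then filtration through a short pad of silica gel, CaCO3, PhMe, 70 °C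
Reagents that add atoms: none
Why: Proposed new method: the primary amine condenses with 11 to an iminium ion that accepts the doubly activated C–H carbon of 7 at its β-carbon (first bond, ring atoms C2–C3, giving 12); K2CO3 then equilibrates 12 to its chloro enolate, which closes the six-membered ring by a reversible 6-(enolendo)-exo-trig aldol addition onto the aldehyde and the oxirane by 3-exo-tet displacement of chloride (second bond, C5–C6, giving 13), and warming expels PhSOH by thermal syn-elimination to leave the C2=C3 double bond. The closest known reaction type is the amine-catalysed Michael/aldol/SN2 epoxy-annulation of γ-chloro-β-keto esters with enals, joined here with primary-amine iminium activation of α-branched enals and the β-keto sulfoxide route to enones; an α-silyloxy enal as acceptor and a β-keto sulfoxide as donor are not known to have been used in it. C3 of 12 is set by the catalyst, which shields one face of the iminium β-carbon; C4, α to the aldehyde, epimerises and enters the chair-like closure with its silyloxy group equatorial, where it avoids a 1,3-diaxial contact with the axial chlorine. C5 and C6 follow from that chair with the C3 substituent equatorial, since only the aldolate with alkoxide and chloride trans-diaxial can close to the oxirane and the others revert by retro-aldol; this puts the oxirane oxygen cis to the C4 oxygen and trans to the C3 substituent. The step needs C2 rather than C6 to act as Michael donor and 1,4- rather than 1,2-addition, which the far higher acidity of the sulfinyl-activated C–H and the soft iminium acceptor should secure, and it needs the aldol to outrun retro-Michael loss of the C3 information. The elimination can only run towards C3, which holds the sole β-hydrogen, and it removes the C2, C3 and sulfur stereocentres together with the activating group, so that all sulfur and C2 epimers converge on one enantiomer of 14.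

Step 7
Reactants: 14 (1R,5R,6R)-5-(TBS-oxy)-4-[(TBS-oxy)methyl]-1-farnesyl-7-oxabicyclo[4.1.0]hept-3-en-2-one
Product: 15 (1R,5R,6R)-5-(TBS-oxy)-4-(hydroxymethyl)-1-farnesyl-7-oxabicyclo[4.1.0]hept-3-en-2-one
Conditions: HF·pyridine, pyridine, THF, 0 °C
Reagents that add atoms: none
Why: the unhindered primary allylic silyl ether should be cleaved much faster by buffered HF·pyridine than the secondary one flanked by the oxirane (selective desilylation), and the buffered medium leaves the epoxy enone and its stereocentres untouched.

Step 8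
Reactants: 16 (R)-mevalonolactone
Product: 18 SEM (3R)-3,5-dihydroxy-3-methylpentanoate, via potassium (R)-mevalonate 17 (not isolated)
Conditions: KOH, H2O, rt, then evaporation; SEMCl, DMF, 0 °C to rt
Reagents that add atoms: potassium hydroxide [K+].[OH-]; 2-(trimethylsilyl)ethoxymethyl chloride C[Si](C)(C)CCOCCl
Why: saponification of the δ-lactone and O-alkylation of the carboxylate with the reactive alkoxymethyl chloride (SN2 esterification) fix the former lactone carbonyl as the protected acid terminus; the quaternary stereocentre is not touched.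

Step 9
Reactants: 18 SEM (3R)-3,5-dihydroxy-3-methylpentanoate
Product: 20 (3R)-3-hydroxy-3-methyl-5-oxo-5-(SEM-oxy)pentanoic acid, via hydroxy aldehyde 19 (not isolated)
Conditions: (2,2,6,6-tetramethylpiperidin-1-yl)oxyl (cat.), NaOCl (cat.), NaClO2, MeCN/phosphate buffer pH 6.7, 35 °C
Reagents that add atoms: sodium chlorite [Na+].[O-]Cl=O
Why: the oxoammonium/chlorite oxidation converts only the primary alcohol into the acid at near-neutral pH, the tertiary alcohol and the ester are inert, and the quaternary centre cannot epimerise.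

Step 10
Reactants: 15 (1R,5R,6R)-5-(TBS-oxy)-4-(hydroxymethyl)-1-farnesyl-7-oxabicyclo[4.1.0]hept-3-en-2-one; 20 (3R)-3-hydroxy-3-methyl-5-oxo-5-(SEM-oxy)pentanoic acid
Product: 21 [(1R,5R,6R)-5-(TBS-oxy)-2-oxo-1-farnesyl-7-oxabicyclo[4.1.0]hept-3-en-4-yl]methyl SEM (3R)-3-hydroxy-3-methylpentanedioate
Conditions: N-ethyl-N′-(3-dimethylaminopropyl)carbodiimide hydrochloride, 4-(dimethylamino)pyridine (cat.), CH2Cl2, 0 °C to rt
Reagents that add atoms: none
Why: Steglich esterification of the only free hydroxyl of 15; the tertiary hydroxyl of 20 is too hindered to compete, and no stereocentre is affected (the descriptor at the side-chain centre is R here only because of the priority of the SEM ester arm).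

Step 11
Reactants: 21 [(1R,5R,6R)-5-(TBS-oxy)-2-oxo-1-farnesyl-7-oxabicyclo[4.1.0]hept-3-en-4-yl]methyl SEM (3R)-3-hydroxy-3-methylpentanedioate
Product: 22 [(1R,5R,6R)-5-hydroxy-2-oxo-1-farnesyl-7-oxabicyclo[4.1.0]hept-3-en-4-yl]methyl hydrogen (3S)-3-hydroxy-3-methylpentanedioate (target)
Conditions: 48% aq. HF, MeCN, 0 °C to rt
Reagents that add atoms: none
Why: fluoride-induced cleavage should remove the secondary silyl ether and, by attack at silicon with loss of ethene and formaldehyde, the SEM ester, under conditions that epoxyquinols and the allylic ester are expected to tolerate; no stereocentre is touched.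

**Compound list**

1 | methyl 2-chloro-3-oxobutanoate | CC(=O)C(Cl)C(=O)OC | starting material
2 | (2E,6E)-farnesyl bromide | CC(C)=CCC/C(C)=C/CC/C(C)=C/CBr | starting material
3 | methyl (4E,8E)-2-acetyl-2-chloro-5,9,13-trimethyltetradeca-4,8,12-trienoate (racemic) | COC(=O)C(Cl)(C(C)=O)C/C=C(\C)CC/C=C(\C)CCC=C(C)C | intermediate
4 | methyl (4E,8E)-2-chloro-5,9,13-trimethyltetradeca-4,8,12-trienoate (racemic) | COC(=O)C(Cl)C/C=C(\C)CC/C=C(\C)CCC=C(C)C | intermediate
5 | methyl phenyl sulfoxide (racemic) | CS(=O)c1ccccc1 | starting material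
6 | lithiomethyl phenyl sulfoxide | [Li]CS(=O)c1ccccc1 | intermediate
7 | (5E,9E)-3-chloro-6,10,14-trimethyl-1-(phenylsulfinyl)pentadeca-5,9,13-trien-2-one (mixture at C3 and sulfur) | O=S(c1ccccc1)CC(=O)C(Cl)C/C=C(\C)CC/C=C(\C)CCC=C(C)C | intermediate
8 | (tert-butyldimethylsilyloxy)acetaldehyde | O=CCO[Si](C)(C)C(C)(C)C | starting material
9 | 2,4-bis(TBS-oxy)-3-hydroxybutanal (mixture of stereoisomers) | O=CC(O[Si](C)(C)C(C)(C)C)C(O)CO[Si](C)(C)C(C)(C)C | intermediate
10 | 2,4-bis(TBS-oxy)-3-(methylsulfonyloxy)butanal | O=CC(O[Si](C)(C)C(C)(C)C)C(OS(C)(=O)=O)CO[Si](C)(C)C(C)(C)C | intermediate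
11 | (2Z)-2,4-bis(TBS-oxy)but-2-enal | O=C/C(O[Si](C)(C)C(C)(C)C)=C/CO[Si](C)(C)C(C)(C)C | intermediate
12 | (3R,8E,12E)-2-(TBS-oxy)-3-[(TBS-oxy)methyl]-6-chloro-9,13,17-trimethyl-5-oxo-4-(phenylsulfinyl)octadeca-8,12,16-trienal (C2, C4, C6 and sulfur not fixed) | O=CC(O[Si](C)(C)C(C)(C)C)[C@@H](CO[Si](C)(C)C(C)(C)C)C(S(=O)c1ccccc1)C(=O)C(Cl)C/C=C(\C)CC/C=C(\C)CCC=C(C)C | intermediate
13 | (1R,4R,5R,6R)-5-(TBS-oxy)-4-[(TBS-oxy)methyl]-3-(phenylsulfinyl)-1-farnesyl-7-oxabicyclo[4.1.0]heptan-2-one (epimers at C3 and sulfur) | CC(C)=CCC/C(C)=C/CC/C(C)=C/C[C@@]12O[C@@H]1[C@H](O[Si](C)(C)C(C)(C)C)[C@@H](CO[Si](C)(C)C(C)(C)C)C(S(=O)c3ccccc3)C2=O | intermediate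
14 | (1R,5R,6R)-5-(TBS-oxy)-4-[(TBS-oxy)methyl]-1-farnesyl-7-oxabicyclo[4.1.0]hept-3-en-2-one | CC(C)=CCC/C(C)=C/CC/C(C)=C/C[C@@]12O[C@@H]1[C@H](O[Si](C)(C)C(C)(C)C)C(CO[Si](C)(C)C(C)(C)C)=CC2=O | intermediate
15 | (1R,5R,6R)-5-(TBS-oxy)-4-(hydroxymethyl)-1-farnesyl-7-oxabicyclo[4.1.0]hept-3-en-2-one | CC(C)=CCC/C(C)=C/CC/C(C)=C/C[C@@]12O[C@@H]1[C@H](O[Si](C)(C)C(C)(C)C)C(CO)=CC2=O | intermediate
16 | (R)-mevalonolactone, (4R)-4-hydroxy-4-methyloxan-2-one | O=C1C[C@](C)(O)CCO1 | starting material
17 | potassium (3R)-3,5-dihydroxy-3-methylpentanoate | [K+].[O-]C(=O)C[C@](C)(O)CCO | intermediate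
18 | SEM (3R)-3,5-dihydroxy-3-methylpentanoate | OCC[C@@](C)(O)CC(=O)OCOCC[Si](C)(C)C | intermediate
19 | SEM (3R)-3-hydroxy-3-methyl-5-oxopentanoate | O=CC[C@@](C)(O)CC(=O)OCOCC[Si](C)(C)C | intermediate
20 | (3R)-3-hydroxy-3-methyl-5-oxo-5-(SEM-oxy)pentanoic acid | OC(=O)C[C@@](C)(O)CC(=O)OCOCC[Si](C)(C)C | intermediate
21 | [(1R,5R,6R)-5-(TBS-oxy)-2-oxo-1-farnesyl-7-oxabicyclo[4.1.0]hept-3-en-4-yl]methyl SEM (3R)-3-hydroxy-3-methylpentanedioate | CC(C)=CCC/C(C)=C/CC/C(C)=C/C[C@@]12O[C@@H]1[C@H](O[Si](C)(C)C(C)(C)C)C(COC(=O)C[C@@](C)(O)CC(=O)OCOCC[Si](C)(C)C)=CC2=O | intermediate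
22 | [(1R,5R,6R)-5-hydroxy-2-oxo-1-farnesyl-7-oxabicyclo[4.1.0]hept-3-en-4-yl]methyl hydrogen (3S)-3-hydroxy-3-methylpentanedioate | CC(C)=CCC/C(C)=C/CC/C(C)=C/C[C@@]12O[C@@H]1[C@H](O)C(COC(=O)C[C@@](C)(O)CC(=O)O)=CC2=O | target

**Summary**

Total step count: 11. Longest linear sequence: 7 steps (steps 1, 2, 3, 6, 7, 10, 11).

Steps most likely to fail:

1. Step 6. The conjugate addition to the electron-rich α-silyloxy enal may be sluggish, and the amine catalyst may be consumed by the α-chloro ketone. The stereochemical relay may also leak, through retro-Michael equilibration or closure through the less favoured chair, which would lower the enantiomeric purity once C3 is erased.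

2. Step 11. HF may open the oxirane or add to the trisubstituted olefins, the alkoxymethyl ester may be cleaved incompletely, or the acyl group may migrate to the C4 hydroxyl.
Fallback, from 17 and 15 to 22, with a protecting group removed under neutral conditions: salt 17 is alkylated with allyl bromide (DMF) to allyl (3R)-3,5-dihydroxy-3-methylpentanoate F2. This is oxidised as in step 9 to (3R)-5-(allyloxy)-3-hydroxy-3-methyl-5-oxopentanoic acid F3 and coupled with 15 as in step 10 to the allyl diester F4. Buffered HF·pyridine removes the silyl ether to give the hydroxy allyl diester F5. A zerovalent palladium complex, Pd(PPh3)4, with N-methylaniline as allyl acceptor then frees the acid and gives 22.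

3. Step 3. The basic sulfinyl carbanion may deprotonate the α-chloro ester, which then condenses with itself instead of being acylated.
Fallback, from 5 and 2 to 7, with the order of bond formation reversed: 5 is acylated with ethyl chloroacetate (LiN(iPr)2, THF, −78 °C) to give 1-chloro-3-(phenylsulfinyl)propan-2-one F1. Its dianion (LiN(iPr)2, 2.2 equiv, THF, −78 °C) is alkylated with 2 at the chlorine-bearing γ-carbon, as is known for β-keto sulfoxide dianions, to give 7; steps 1 and 2 are then not needed.

**Further compounds**

F1 | step 3 | 1-chloro-3-(phenylsulfinyl)propan-2-one | O=C(CCl)CS(=O)c1ccccc1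
F2 | step 11 | allyl (3R)-3,5-dihydroxy-3-methylpentanoate | OCC[C@@](C)(O)CC(=O)OCC=C
F3 | step 11 | (3R)-5-(allyloxy)-3-hydroxy-3-methyl-5-oxopentanoic acid | OC(=O)C[C@@](C)(O)CC(=O)OCC=C
F4 | step 11 | allyl [(1R,5R,6R)-5-(TBS-oxy)-2-oxo-1-farnesyl-7-oxabicyclo[4.1.0]hept-3-en-4-yl]methyl (3S)-3-hydroxy-3-methylpentanedioate | CC(C)=CCC/C(C)=C/CC/C(C)=C/C[C@@]12O[C@@H]1[C@H](O[Si](C)(C)C(C)(C)C)C(COC(=O)C[C@@](C)(O)CC(=O)OCC=C)=CC2=O
F5 | step 11 | allyl [(1R,5R,6R)-5-hydroxy-2-oxo-1-farnesyl-7-oxabicyclo[4.1.0]hept-3-en-4-yl]methyl (3S)-3-hydroxy-3-methylpentanedioate | CC(C)=CCC/C(C)=C/CC/C(C)=C/C[C@@]12O[C@@H]1[C@H](O)C(COC(=O)C[C@@](C)(O)CC(=O)OCC=C)=CC2=O
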